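**Plan**

1. Retrosynthesis: the Cα–Cβ bond of the propanone bridge is cut first (aldol condensation, then 1,4-reduction), giving a ring A methyl ketone and a ring B aldehyde. Ring B is cut at the aryl–prenyl bond and the O–methyl bond. Ring A is cut at the C4–C4a bond of the pyran ring, then at the ether O1–C2 bond.
2. Forward: 2,4,6-trihydroxyacetophenone is O-propargylated at the para oxygen, and the pyran ring is closed onto ring A by gold-catalysed 6-endo-dig hydroarylation. The chromene is hydrogenated while no prenyl group is in the molecule. The prenylated ring B aldehyde is then joined by aldol condensation, and the enone is reduced with copper hydride.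
3. Enabling feature: in the 4-alkoxy-2,6-dihydroxyacetophenone the two ring carbons flanking the ether oxygen (the future C4a and C8) are equivalent by the mirror plane through C1 and C4. Each is ortho or para to three oxygen donors and only meta to the acetyl group, and the gem-dimethyl carbon folds the alkyne over them. Closure can therefore give only the linear 6-acyl-5,7-dihydroxychroman.
4. Stereochemistry: the target has no stereocentre and no stereodefined double bond. The E-enone formed in the aldol condensation is removed again by the conjugate reduction.

Key step: step 2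

Remark: the four starting materials are taken as commercial, and ring A is numbered as a chroman (O1, C2, C3, C4, C4a, C5 to C8, C8a).

**Route**

Step 1
Reactants: 1 2,4,6-trihydroxyacetophenone; 2 3-chloro-3-methylbut-1-yne
Product: 3 1-[2,6-dihydroxy-4-(2-methylbut-3-yn-2-yloxy)phenyl]ethanone
Conditions: DBU (1.1 equiv), CuCl2·2H2O (1 mol %), MeCN, 0 °C
Reagents that add atoms: none
Why: Copper-catalysed propargylic etherification of a phenol (substitution through a copper acetylide/allenylidene ion pair) should take place at the para hydroxyl, which is the most acidic one and the only one not hydrogen-bonded to the acetyl group.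

Step 2
Reactants: 3 1-[2,6-dihydroxy-4-(2-methylbut-3-yn-2-yloxy)phenyl]ethanone
Product: 4 1-(5,7-dihydroxy-2,2-dimethyl-2H-chromen-6-yl)ethanone
Conditions: Ph3PAuNTf2 (3 mol %), CH2Cl2, rt
Reagents that add atoms: none
Why: Cationic monovalent gold coordinates the terminal alkyne, the ring A carbon ortho to the ether oxygen attacks the terminal alkyne carbon anti to gold in a Friedel–Crafts manner, and rearomatisation with protodeauration releases the 2H-chromene and the catalyst. The closest known reaction type is the gold- or PtCl4-catalysed intramolecular hydroarylation of aryl propargyl ethers to 2H-chromenes. The pyran ring closes in the 6-endo-dig mode and no stereocentre is formed. The step needs endo closure over 5-exo-dig closure (which would give a 3-methylene-2,3-dihydrobenzofuran); the inductive pull of the propargylic oxygen places the developing positive charge on the terminal alkyne carbon and the gem-dimethyl group folds the tether towards the ring, which should secure the endo mode. Site selectivity is not an issue, because the two carbons flanking the ether oxygen are related by the mirror plane of the 4-alkoxy-2,6-dihydroxyacetophenone, so only the linear 6-acetyl-5,7-dihydroxy isomer can arise.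

Step 3
Reactants: 4 1-(5,7-dihydroxy-2,2-dimethyl-2H-chromen-6-yl)ethanone
Product: 5 1-(5,7-dihydroxy-2,2-dimethylchroman-6-yl)ethanone
Conditions: H2 (1 atm), 10% Pd/C, EtOAc, rt
Reagents that add atoms: none
Why: Heterogeneous catalytic hydrogenation should saturate the cis-disubstituted styrene-type C3=C4 bond at 1 atm while leaving the hydrogen-bonded aryl ketone and the aryl ether untouched, and it is placed here because no prenyl group is yet present.

Step 4
Reactants: 5 1-(5,7-dihydroxy-2,2-dimethylchroman-6-yl)ethanone
Product: 6 1-[5,7-bis(methoxymethoxy)-2,2-dimethylchroman-6-yl]ethanone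
Conditions: NaH (2.4 equiv), MOMCl (2.4 equiv), DMF, 0 °C to rt
Reagents that add atoms: chloromethyl methyl ether (MOMCl), COCCl
Why: Williamson-type O-alkylation of the two sodium phenoxides with the hard electrophile MOMCl should mask both chelated hydroxyls, which removes acidic protons for the aldol and hydride steps and rules out flavanone formation from the later enone.

Step 5
Reactants: 7 3-bromo-4,5-dihydroxybenzaldehyde
Product: 8 3-bromo-5-hydroxy-4-methoxybenzaldehyde
Conditions: MeI (1.05 equiv), Li2CO3 (1.5 equiv), DMF, 45 °C
Reagents that add atoms: iodomethane (MeI), CI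
Why: Regioselective Williamson methylation should occur at the hydroxyl para to the aldehyde and ortho to bromine, because it is the more acidic one and the weak base Li2CO3 generates only that phenoxide.

Step 6
Reactants: 8 3-bromo-5-hydroxy-4-methoxybenzaldehyde
Product: 9 3-bromo-4-methoxy-5-(methoxymethoxy)benzaldehyde
Conditions: MOMCl (1.3 equiv), K2CO3 (2 equiv), acetone, rt
Reagents that add atoms: chloromethyl methyl ether (MOMCl), COCCl
Why: Williamson-type acetal formation on the remaining phenol keeps it out of the coupling, aldol and hydride steps, and the aldehyde is not affected.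

Step 7
Reactants: 9 3-bromo-4-methoxy-5-(methoxymethoxy)benzaldehyde; 10 tributyl(3-methylbut-2-en-1-yl)stannane
Product: 11 4-methoxy-3-(methoxymethoxy)-5-(3-methylbut-2-en-1-yl)benzaldehyde
Conditions: Pd(PPh3)4 (5 mol %), DMF, 100 °C
Reagents that add atoms: none
Why: Migita–Kosugi–Stille coupling (oxidative addition of zerovalent palladium to the aryl bromide, transmetalation with the allylic stannane, reductive elimination at the less substituted terminus of the prenyl ligand) should give the linear prenyl arene, the aldehyde and the MOM acetal being inert.

Step 8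
Reactants: 6 1-[5,7-bis(methoxymethoxy)-2,2-dimethylchroman-6-yl]ethanone; 11 4-methoxy-3-(methoxymethoxy)-5-(3-methylbut-2-en-1-yl)benzaldehyde
Product: 13 (E)-1-[5,7-bis(methoxymethoxy)-2,2-dimethylchroman-6-yl]-3-[4-methoxy-3-(methoxymethoxy)-5-(3-methylbut-2-en-1-yl)phenyl]prop-2-en-1-one, via beta-hydroxy ketone 12 (not isolated)
Conditions: KOH (50% aq., excess), EtOH, rt
Reagents that add atoms: none
Why: Claisen–Schmidt aldol condensation between the only enolisable partner (the methyl ketone) and the non-enolisable aldehyde, with E1cB loss of water, should give the E-enone under thermodynamic control, the acetals, the prenyl group and the chroman ether being stable to hydroxide.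

Step 9
Reactants: 13 (E)-1-[5,7-bis(methoxymethoxy)-2,2-dimethylchroman-6-yl]-3-[4-methoxy-3-(methoxymethoxy)-5-(3-methylbut-2-en-1-yl)phenyl]prop-2-en-1-one
Product: 14 1-[5,7-bis(methoxymethoxy)-2,2-dimethylchroman-6-yl]-3-[4-methoxy-3-(methoxymethoxy)-5-(3-methylbut-2-en-1-yl)phenyl]propan-1-one
Conditions: Cu(OAc)2·H2O (5 mol %), 1,2-bis(diphenylphosphino)benzene (5 mol %), PhMe2SiH (1.5 equiv), t-BuOH (1.5 equiv), toluene, rt
Reagents that add atoms: none
Why: Copper hydride-catalysed conjugate reduction (hydride delivery to the β-carbon, protonation of the copper enolate by t-BuOH, regeneration of Cu–H by the silane) should reduce only the polarised enone C=C, because a phosphine-ligated copper hydride does not add to the unactivated trisubstituted prenyl alkene and the twisted di-ortho-substituted aryl ketone resists 1,2-reduction.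

Step 10
Reactants: 14 1-[5,7-bis(methoxymethoxy)-2,2-dimethylchroman-6-yl]-3-[4-methoxy-3-(methoxymethoxy)-5-(3-methylbut-2-en-1-yl)phenyl]propan-1-one
Product: 15 1-(5,7-dihydroxy-2,2-dimethylchroman-6-yl)-3-[3-hydroxy-4-methoxy-5-(3-methylbut-2-en-1-yl)phenyl]propan-1-one
Conditions: HCl (3 M aq., 5 equiv), MeOH, rt to 40 °C
Reagents that add atoms: none
Why: Acid-catalysed transacetalisation to methanol should remove the three MOM groups, and the mild conditions should spare the chroman ether and the prenyl alkene, which has no ortho hydroxyl to cyclise onto (its ring neighbours are the methoxy carbon and a CH).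

**Compound list**

1 | 2,4,6-trihydroxyacetophenone | CC(=O)c1c(O)cc(O)cc1O | starting material
2 | 3-chloro-3-methylbut-1-yne | C#CC(C)(C)Cl | starting material
3 | 1-[2,6-dihydroxy-4-(2-methylbut-3-yn-2-yloxy)phenyl]ethanone | CC(=O)c1c(O)cc(OC(C)(C)C#C)cc1O | intermediate
4 | 1-(5,7-dihydroxy-2,2-dimethyl-2H-chromen-6-yl)ethanone | CC(=O)c1c(O)cc2OC(C)(C)C=Cc2c1O | intermediate
5 | 1-(5,7-dihydroxy-2,2-dimethylchroman-6-yl)ethanone | CC(=O)c1c(O)cc2OC(C)(C)CCc2c1O | intermediate
6 | 1-[5,7-bis(methoxymethoxy)-2,2-dimethylchroman-6-yl]ethanone | CC(=O)c1c(OCOC)cc2OC(C)(C)CCc2c1OCOC | intermediate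
7 | 3-bromo-4,5-dihydroxybenzaldehyde | O=Cc1cc(O)c(O)c(Br)c1 | starting material
8 | 3-bromo-5-hydroxy-4-methoxybenzaldehyde | COc1c(O)cc(C=O)cc1Br | intermediate
9 | 3-bromo-4-methoxy-5-(methoxymethoxy)benzaldehyde | COCOc1cc(C=O)cc(Br)c1OC | intermediate
10 | tributyl(3-methylbut-2-en-1-yl)stannane | CCCC[Sn](CCCC)(CCCC)CC=C(C)C | starting material
11 | 4-methoxy-3-(methoxymethoxy)-5-(3-methylbut-2-en-1-yl)benzaldehyde | COCOc1cc(C=O)cc(CC=C(C)C)c1OC | intermediate
12 | beta-hydroxy ketone aldol adduct, 1-[5,7-bis(methoxymethoxy)-2,2-dimethylchroman-6-yl]-3-hydroxy-3-[4-methoxy-3-(methoxymethoxy)-5-(3-methylbut-2-en-1-yl)phenyl]propan-1-one (racemic, not isolated) | COCOc1cc(C(O)CC(=O)c2c(OCOC)cc3OC(C)(C)CCc3c2OCOC)cc(CC=C(C)C)c1OC | intermediate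
13 | (E)-1-[5,7-bis(methoxymethoxy)-2,2-dimethylchroman-6-yl]-3-[4-methoxy-3-(methoxymethoxy)-5-(3-methylbut-2-en-1-yl)phenyl]prop-2-en-1-one | COCOc1cc(/C=C/C(=O)c2c(OCOC)cc3OC(C)(C)CCc3c2OCOC)cc(CC=C(C)C)c1OC | intermediate
14 | 1-[5,7-bis(methoxymethoxy)-2,2-dimethylchroman-6-yl]-3-[4-methoxy-3-(methoxymethoxy)-5-(3-methylbut-2-en-1-yl)phenyl]propan-1-one | COCOc1cc(CCC(=O)c2c(OCOC)cc3OC(C)(C)CCc3c2OCOC)cc(CC=C(C)C)c1OC | intermediate
15 | 1-(5,7-dihydroxy-2,2-dimethylchroman-6-yl)-3-[3-hydroxy-4-methoxy-5-(3-methylbut-2-en-1-yl)phenyl]propan-1-one | COc1c(O)cc(CCC(=O)c2c(O)cc3OC(C)(C)CCc3c2O)cc1CC=C(C)C | target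

**Summary**

Total step count: 10. Longest linear sequence: 7 steps (steps 1, 2, 3, 4, 8, 9, 10).

Steps most likely to fail:

Step 1. The phloroglucinol-type anion is ambident, so propargylation at a ring carbon and alkylation of a second oxygen may compete with the wanted mono-O-alkylation. The fallback sets out from 1 and comes back to the route at 4, leaving out compound 3. Compound 1 is condensed with 3-methylbut-2-enal (ethylenediammonium diacetate cat., toluene, 100 °C, or pyridine at reflux). A Knoevenagel-type C-alkenylation at the ring carbon between two oxygens is followed by oxa-6π-electrocyclisation of the resulting ortho-quinone methide, in which the non-chelated para oxygen should be the one that closes the ring. This path gives up the regiochemical certainty of the ether route, so the angular isomer and double annulation would have to be held down by stoichiometry and removed by chromatography. This fallback makes no compound that the list does not hold (F0).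

Step 2. The gold catalyst may be slowed by binding to the ortho-hydroxy ketone, exo closure may compete, and the tertiary propargylic ether may ionise under Lewis acid activation. The fallback sets out from 3 and comes back at 5, so step 3 is no longer needed. The alkyne is semi-hydrogenated (H2, Pd/CaCO3 poisoned with Pb(OAc)2, quinoline, EtOAc) to 1-[2,6-dihydroxy-4-(2-methylbut-3-en-2-yloxy)phenyl]ethanone F1. Heating (toluene or N,N-diethylaniline, 110–140 °C) should bring about the aromatic Claisen rearrangement to 1-[2,4,6-trihydroxy-3-(3-methylbut-2-en-1-yl)phenyl]ethanone F2; here the same aryl–CH2 bond arises by a [3,3] shift and not by ring closure. Acid-catalysed hydroalkoxylation of the prenyl group (Amberlyst 15 or p-TsOH, toluene, 60–80 °C) should then close the pyran ring through the non-chelated para oxygen to give 5. Closure through a chelated ortho oxygen would give the angular isomer, which would have to be separated.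

Step 7. Allylic transposition during transmetalation may deliver the reverse-prenyl (1,1-dimethylallyl) isomer, and protodestannylation may outrun the coupling next to the ortho methoxy group. The fallback sets out from 9 and comes back at 11. Suzuki–Miyaura coupling of 9 with allylboronic acid pinacol ester (PdCl2(dppf), K2CO3, dioxane/H2O, 80 °C) should give 3-allyl-4-methoxy-5-(methoxymethoxy)benzaldehyde F3, in which transposition has no consequence. Cross-metathesis of the terminal alkene with excess 2-methylbut-2-ene (second-generation Grubbs catalyst, CH2Cl2, 40 °C) should then build the prenyl group and give 11.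

**Further compounds**

F0 | step 1 | none | none
F1 | step 2 | 1-[2,6-dihydroxy-4-(2-methylbut-3-en-2-yloxy)phenyl]ethanone | CC(=O)c1c(O)cc(OC(C)(C)C=C)cc1O
F2 | step 2 | 1-[2,4,6-trihydroxy-3-(3-methylbut-2-en-1-yl)phenyl]ethanone | CC(=O)c1c(O)cc(O)c(CC=C(C)C)c1O
F3 | step 7 | 3-allyl-4-methoxy-5-(methoxymethoxy)benzaldehyde | COCOc1cc(C=O)cc(CC=C)c1OC
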